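**Retrosynthetic overview**

- Numbering: C1 is the methyl-bearing quaternary fusion carbon, C2 and C3 are CH2, C4 is the isopropyl carbinol, C5 is the fusion CH (ring A = C1–C5); C6 carries the acyloxy group, C7 is CH2, C8(CH3)=C9, C10 is CH2 (ring B = C1, C5–C10).
- Feature: at the enol oxidation level of C6, ring B holds C8=C9 and C5=C6–O as a 1,4-diene around the doubly allylic C7, with quaternary C1 between C5 and C10. This is the pattern left by a cis-divinylcyclopropane rearrangement.
- Disconnections: the C6 ester (late acylation); C6–OH from the C6 ketone, itself from the C5=C6 silyl enol ether; C8–CH3 from a C8 ester; ring B (bonds C7–C8 and C1–C10) from siloxydiene 7 plus vinyldiazoacetate 11 by carbenoid cyclopropanation and Cope rearrangement.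
- Ring order: ring A is taken intact from (S)-terpinen-4-ol by ozonolysis and aldol ring contraction, which supplies C4. Ring B is closed second, in the key step, which sets C1. C5 and C6 follow by protonation and hydroxyl-directed reduction.

Key step: step 10

Remark (assumptions): (S)-(+)-terpinen-4-ol is taken as purchasable in high enantiomeric purity, and the S antipode of the catalyst in step 10 is chosen on the assumption that the facial sense known for styrene with aryldiazoacetates [(S)-catalyst gives the (1R,2S)-cyclopropane] carries over to diene 7.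

**Route**

Step 1
Reactants: 1 (S)-(+)-terpinen-4-ol
Product: 2 triethyl{[(1S)-4-methyl-1-(propan-2-yl)cyclohex-3-en-1-yl]oxy}silane
Conditions: Et3SiOTf, 2,6-lutidine, CH2Cl2, 0 °C
Reagents that add atoms: triethylsilyl triflate (TESOTf), CC[Si](CC)(CC)OS(=O)(=O)C(F)(F)F
Why: Silylation of a tertiary alcohol with a silyl triflate; the silyl ether later blocks O–H insertion by the carbenoid and retro-aldol cleavage, and the carbinol stereocenter (future C4) is not touched.

Step 2
Reactants: 2 triethyl{[(1S)-4-methyl-1-(propan-2-yl)cyclohex-3-en-1-yl]oxy}silane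
Product: 3 (3S)-6-oxo-3-(propan-2-yl)-3-(triethylsilyloxy)heptanal
Conditions: O3, CH2Cl2, −78 °C; then PPh3, −78 °C → rt
Reagents that add atoms: ozone, [O-][O+]=O
Why: Ozonolysis with reductive work-up opens the trisubstituted ring alkene to a methyl ketone and an aldehyde, and the tertiary silyl ether is inert to it.

Step 3
Reactants: 3 (3S)-6-oxo-3-(propan-2-yl)-3-(triethylsilyloxy)heptanal
Product: 4 (5R)-2-methyl-5-(propan-2-yl)-5-(triethylsilyloxy)cyclopent-1-ene-1-carbaldehyde
Conditions: Bn2NH·CF3CO2H (30 mol %), toluene, 50 °C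
Reagents that add atoms: none
Why: Amine-salt-catalysed intramolecular aldol condensation: the aldehyde forms the enamine much faster than the ketone, adds 5-exo to the methyl ketone and dehydrates to the cyclopentenecarbaldehyde (the regiochemistry known for 6-oxoheptanals under piperidinium acetate), while the silyl ether should prevent retro-aldol loss of the carbinol.

Step 4
Reactants: 4 (5R)-2-methyl-5-(propan-2-yl)-5-(triethylsilyloxy)cyclopent-1-ene-1-carbaldehyde
Product: 5 1-[(5R)-2-methyl-5-(propan-2-yl)-5-(triethylsilyloxy)cyclopent-1-en-1-yl]ethan-1-ol (both carbinol epimers)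
Conditions: MeMgBr, THF, −78 → 0 °C
Reagents that add atoms: methylmagnesium bromide, C[Mg]Br
Why: Grignard 1,2-addition to the hindered enal; the new carbinol center is oxidised in step 5, so its configuration does not matter.

Step 5
Reactants: 5 1-[(5R)-2-methyl-5-(propan-2-yl)-5-(triethylsilyloxy)cyclopent-1-en-1-yl]ethan-1-ol
Product: 6 1-[(5R)-2-methyl-5-(propan-2-yl)-5-(triethylsilyloxy)cyclopent-1-en-1-yl]ethan-1-one
Conditions: Dess–Martin periodinane, CH2Cl2, rt
Reagents that add atoms: none
Why: Dess–Martin oxidation of the secondary allylic alcohol gives the methyl enone without affecting the silyl ether or the tetrasubstituted alkene.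

Step 6
Reactants: 6 1-[(5R)-2-methyl-5-(propan-2-yl)-5-(triethylsilyloxy)cyclopent-1-en-1-yl]ethan-1-one
Product: 7 tert-butyldimethyl({1-[(5R)-2-methyl-5-(propan-2-yl)-5-(triethylsilyloxy)cyclopent-1-en-1-yl]ethenyl}oxy)silane
Conditions: t-BuMe2SiOTf, Et3N, CH2Cl2, 0 °C
Reagents that add atoms: tert-butyldimethylsilyl triflate (TBSOTf), CC(C)(C)[Si](C)(C)OS(=O)(=O)C(F)(F)F
Why: Soft enolisation and O-silylation of the methyl ketone; flanked by the C1 methyl and quaternary C4, the acetyl group is twisted out of conjugation, so the proton should be lost from the acetyl methyl to give the cross-conjugated 2-siloxydiene.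

Step 7
Reactants: 8 methyl acetoacetate
Product: 9 methyl 2-diazo-3-oxobutanoate
Conditions: 4-acetamidobenzenesulfonyl azide, Et3N, MeCN, 0 °C → rt
Reagents that add atoms: 4-acetamidobenzenesulfonyl azide (p-ABSA), CC(=O)Nc1ccc(cc1)S(=O)(=O)N=[N+]=[N-]
Why: Regitz diazo transfer to the active methylene of a β-keto ester.

Step 8
Reactants: 9 methyl 2-diazo-3-oxobutanoate
Product: 10 methyl 2-diazo-3-hydroxybutanoate (racemic)
Conditions: NaBH4, MeOH, 0 °C
Reagents that add atoms: none
Why: Borohydride reduction of the ketone leaves the diazo ester intact, and the carbinol center is removed in step 9.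

Step 9
Reactants: 10 methyl 2-diazo-3-hydroxybutanoate
Product: 11 methyl 2-diazobut-3-enoate
Conditions: POCl3, Et3N, CH2Cl2, 0 °C; cold filtration through silica, used at once as a hexanes solution
Reagents that add atoms: none
Why: Dehydration through the dichlorophosphate (E2 elimination with Et3N) gives the vinyldiazoacetate, which is kept cold and used immediately because it closes to a pyrazole on standing.

Step 10
Reactants: 7 tert-butyldimethyl({1-[(5R)-2-methyl-5-(propan-2-yl)-5-(triethylsilyloxy)cyclopent-1-en-1-yl]ethenyl}oxy)silane; 11 methyl 2-diazobut-3-enoate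
Product: 13 methyl (3R,8aR)-4-(tert-butyldimethylsilyloxy)-8a-methyl-3-(propan-2-yl)-3-(triethylsilyloxy)-1,2,3,5,8,8a-hexahydroazulene-6-carboxylate, via cis-divinylcyclopropane 12 (not isolated)
Conditions: Rh2(S-DOSP)4 (dirhodium tetrakis[(S)-N-(4-dodecylphenylsulfonyl)prolinate], 2 mol %), hexanes, −50 °C → rt, 11 (2.5 equiv) added slowly; then toluene, 80 °C
Reagents that add atoms: none
Why: The dirhodium prolinate decomposes 11 to a donor/acceptor vinylcarbenoid whose carbenoid carbon (future C8) adds across the terminal enol-ether alkene C6=C7 of 7 with the vinyl group cis to the cyclopentenyl group, and cis-divinylcyclopropane 12 then undergoes a [3,3] shift that joins the vinyl terminus C10 to C1 and cleaves C6–C8. The closest known reaction type is the tandem cyclopropanation/Cope rearrangement of vinyldiazoacetates with 2-siloxydienes, the formal (4+3) cycloaddition. Ring B closes in the sigmatropic step through the boat transition state that a cis-divinylcyclopropane must use, with C7–C8 and C1–C10 as the two new skeletal bonds and C5=C6 left as the silyl enol ether. The only new stereocenter, quaternary C1, is under catalyst control: the catalyst fixes the configuration of the cyclopropane (12 as drawn is expected from the S catalyst, by analogy with the sense of the S catalyst with styrene), and the boat relays it so that C10 bonds to the face of C1 anti to the C4 silyloxy group. The step needs reaction at the carbenoid carbon and not at the vinylogous position, which the methyl ester, the prolinate ligands and the hydrocarbon solvent favour, and it needs attack on the terminal alkene only, which the substrate secures because the ring alkene is tetrasubstituted and inert to this carbenoid class. Heating is included because the C1 methyl points into the boat and should slow the Cope step.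

Step 11
Reactants: 13 methyl (3R,8aR)-4-(tert-butyldimethylsilyloxy)-8a-methyl-3-(propan-2-yl)-3-(triethylsilyloxy)-1,2,3,5,8,8a-hexahydroazulene-6-carboxylate
Product: 14 [(3R,8aR)-4-(tert-butyldimethylsilyloxy)-8a-methyl-3-(propan-2-yl)-3-(triethylsilyloxy)-1,2,3,5,8,8a-hexahydroazulen-6-yl]methanol
Conditions: i-Bu2AlH, CH2Cl2, −78 °C; aq. KNaC4H4O6 (potassium sodium tartrate)
Reagents that add atoms: none
Why: 1,2-Reduction of the α,β-unsaturated ester by the aluminium hydride gives the primary allylic alcohol, and the silyl ether and silyl enol ether are inert.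

Step 12
Reactants: 14 [(3R,8aR)-4-(tert-butyldimethylsilyloxy)-8a-methyl-3-(propan-2-yl)-3-(triethylsilyloxy)-1,2,3,5,8,8a-hexahydroazulen-6-yl]methanol
Product: 16 (3R,8aR)-4-(tert-butyldimethylsilyloxy)-6,8a-dimethyl-3-(propan-2-yl)-3-(triethylsilyloxy)-1,2,3,5,8,8a-hexahydroazulene, via allylic mesylate 15 (not isolated)
Conditions: MsCl, Et3N, THF, −40 °C; then LiEt3BH, −78 → 0 °C
Reagents that add atoms: none
Why: Sulfonate formation followed by SN2 hydride displacement at the primary allylic carbon removes the oxygen and should leave C8=C9 in place (direct attack at CH2 is preferred over SN2' for this hydride), and the silyl enol ether tolerates amine base and hydride.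

Step 13
Reactants: 16 (3R,8aR)-4-(tert-butyldimethylsilyloxy)-6,8a-dimethyl-3-(propan-2-yl)-3-(triethylsilyloxy)-1,2,3,5,8,8a-hexahydroazulene
Product: 18 (3R,3aR,8aR)-3-hydroxy-6,8a-dimethyl-3-(propan-2-yl)-2,3,3a,5,8,8a-hexahydroazulen-4(1H)-one, via silyl ether ketone 17 (not isolated)
Conditions: HF·pyridine, pyridine, THF, 0 °C → rt
Reagents that add atoms: none
Why: Protodesilylation of the enol silyl ether with kinetic C-protonation at C5, then slower cleavage of the tertiary triethylsilyl ether; the face of C5 syn to the C1 methyl (axial on the boat-shaped ring B) and to the C4 silyloxy group is shielded, so the proton is expected on the opposite face to give H-5 trans to the C1 methyl, and the buffered base-free medium is chosen because base would draw the β,γ-alkene C8=C9 into conjugation with the C6 ketone and could trigger retro-aldol cleavage.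

Step 14
Reactants: 18 (3R,3aR,8aR)-3-hydroxy-6,8a-dimethyl-3-(propan-2-yl)-2,3,3a,5,8,8a-hexahydroazulen-4(1H)-one
Product: 19 (3R,3aS,4S,8aR)-6,8a-dimethyl-3-(propan-2-yl)-1,2,3,3a,4,5,8,8a-octahydroazulene-3,4-diol (jaeschkeanadiol)
Conditions: Me4NBH(OAc)3, MeCN/AcOH (1:1), −30 → −20 °C
Reagents that add atoms: none
Why: Evans–Saksena hydroxyl-directed reduction: the C4 hydroxyl, cis to C6 on ring A, binds boron and delivers hydride to the face of the C6 ketone on its own side, which should give the 1,3-anti diol with the C6 hydroxyl on the face opposite to the C4 hydroxyl, as in the target.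

Step 15
Reactants: 20 p-coumaric acid
Product: 22 (E)-3-[4-(tert-butyldimethylsilyloxy)phenyl]prop-2-enoic acid, via bis-silyl derivative 21 (not isolated)
Conditions: t-BuMe2SiCl, imidazole, DMF, rt; then AcOH/THF/H2O, rt
Reagents that add atoms: tert-butyldimethylsilyl chloride (TBSCl), CC(C)(C)[Si](C)(C)Cl
Why: Exhaustive silylation followed by selective hydrolysis of the labile silyl ester masks only the phenol.

Step 16
Reactants: 19 (3R,3aS,4S,8aR)-6,8a-dimethyl-3-(propan-2-yl)-1,2,3,3a,4,5,8,8a-octahydroazulene-3,4-diol; 22 (E)-3-[4-(tert-butyldimethylsilyloxy)phenyl]prop-2-enoic acid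
Product: 23 (3R,3aS,4S,8aR)-3-hydroxy-6,8a-dimethyl-3-(propan-2-yl)-1,2,3,3a,4,5,8,8a-octahydroazulen-4-yl (E)-3-[4-(tert-butyldimethylsilyloxy)phenyl]prop-2-enoate
Conditions: EDC·HCl, DMAP, CH2Cl2, rt
Reagents that add atoms: none
Why: Steglich esterification acylates only the secondary C6 hydroxyl because the tertiary C4 hydroxyl is too hindered, and C6 keeps its configuration since its C–O bond is not broken.

Step 17
Reactants: 23 (3R,3aS,4S,8aR)-3-hydroxy-6,8a-dimethyl-3-(propan-2-yl)-1,2,3,3a,4,5,8,8a-octahydroazulen-4-yl (E)-3-[4-(tert-butyldimethylsilyloxy)phenyl]prop-2-enoate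
Product: 24 (3R,3aS,4S,8aR)-3-hydroxy-6,8a-dimethyl-3-(propan-2-yl)-1,2,3,3a,4,5,8,8a-octahydroazulen-4-yl (E)-3-(4-hydroxyphenyl)prop-2-enoate (CNP0265426.1)
Conditions: Bu4NF, AcOH, THF, 0 °C
Reagents that add atoms: none
Why: Fluoride cleavage of the aryl silyl ether, buffered with acetic acid so that the cinnamate ester and the tertiary alcohol are not affected.

**Compound list**

1 | (S)-(+)-terpinen-4-ol, (1S)-4-methyl-1-(propan-2-yl)cyclohex-3-en-1-ol | CC1=CC[C@](O)(C(C)C)CC1 | starting material
2 | triethyl{[(1S)-4-methyl-1-(propan-2-yl)cyclohex-3-en-1-yl]oxy}silane | CC1=CC[C@](O[Si](CC)(CC)CC)(C(C)C)CC1 | intermediate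
3 | (3S)-6-oxo-3-(propan-2-yl)-3-(triethylsilyloxy)heptanal | CC(=O)CC[C@@](O[Si](CC)(CC)CC)(C(C)C)CC=O | intermediate
4 | (5R)-2-methyl-5-(propan-2-yl)-5-(triethylsilyloxy)cyclopent-1-ene-1-carbaldehyde | O=CC1=C(C)CC[C@@]1(O[Si](CC)(CC)CC)C(C)C | intermediate
5 | 1-[(5R)-2-methyl-5-(propan-2-yl)-5-(triethylsilyloxy)cyclopent-1-en-1-yl]ethan-1-ol (both carbinol epimers) | CC(O)C1=C(C)CC[C@@]1(O[Si](CC)(CC)CC)C(C)C | intermediate
6 | 1-[(5R)-2-methyl-5-(propan-2-yl)-5-(triethylsilyloxy)cyclopent-1-en-1-yl]ethan-1-one | CC(=O)C1=C(C)CC[C@@]1(O[Si](CC)(CC)CC)C(C)C | intermediate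
7 | tert-butyldimethyl({1-[(5R)-2-methyl-5-(propan-2-yl)-5-(triethylsilyloxy)cyclopent-1-en-1-yl]ethenyl}oxy)silane | C=C(O[Si](C)(C)C(C)(C)C)C1=C(C)CC[C@@]1(O[Si](CC)(CC)CC)C(C)C | intermediate
8 | methyl acetoacetate | CC(=O)CC(=O)OC | starting material
9 | methyl 2-diazo-3-oxobutanoate | CC(=O)C(=[N+]=[N-])C(=O)OC | intermediate
10 | methyl 2-diazo-3-hydroxybutanoate (racemic) | CC(O)C(=[N+]=[N-])C(=O)OC | intermediate
11 | methyl 2-diazobut-3-enoate | C=CC(=[N+]=[N-])C(=O)OC | intermediate
12 | methyl (1S,2R)-2-(tert-butyldimethylsilyloxy)-1-ethenyl-2-[(5R)-2-methyl-5-(propan-2-yl)-5-(triethylsilyloxy)cyclopent-1-en-1-yl]cyclopropane-1-carboxylate | COC(=O)[C@]1(C=C)C[C@@]1(O[Si](C)(C)C(C)(C)C)C2=C(C)CC[C@@]2(O[Si](CC)(CC)CC)C(C)C | intermediate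
13 | methyl (3R,8aR)-4-(tert-butyldimethylsilyloxy)-8a-methyl-3-(propan-2-yl)-3-(triethylsilyloxy)-1,2,3,5,8,8a-hexahydroazulene-6-carboxylate | COC(=O)C1=CC[C@@]2(C)CC[C@@](O[Si](CC)(CC)CC)(C(C)C)C2=C(O[Si](C)(C)C(C)(C)C)C1 | intermediate
14 | [(3R,8aR)-4-(tert-butyldimethylsilyloxy)-8a-methyl-3-(propan-2-yl)-3-(triethylsilyloxy)-1,2,3,5,8,8a-hexahydroazulen-6-yl]methanol | OCC1=CC[C@@]2(C)CC[C@@](O[Si](CC)(CC)CC)(C(C)C)C2=C(O[Si](C)(C)C(C)(C)C)C1 | intermediate
15 | [(3R,8aR)-4-(tert-butyldimethylsilyloxy)-8a-methyl-3-(propan-2-yl)-3-(triethylsilyloxy)-1,2,3,5,8,8a-hexahydroazulen-6-yl]methyl methanesulfonate | CS(=O)(=O)OCC1=CC[C@@]2(C)CC[C@@](O[Si](CC)(CC)CC)(C(C)C)C2=C(O[Si](C)(C)C(C)(C)C)C1 | intermediate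
16 | (3R,8aR)-4-(tert-butyldimethylsilyloxy)-6,8a-dimethyl-3-(propan-2-yl)-3-(triethylsilyloxy)-1,2,3,5,8,8a-hexahydroazulene | CC1=CC[C@@]2(C)CC[C@@](O[Si](CC)(CC)CC)(C(C)C)C2=C(O[Si](C)(C)C(C)(C)C)C1 | intermediate
17 | (3R,3aR,8aR)-6,8a-dimethyl-3-(propan-2-yl)-3-(triethylsilyloxy)-2,3,3a,5,8,8a-hexahydroazulen-4(1H)-one | CC1=CC[C@@]2(C)CC[C@@](O[Si](CC)(CC)CC)(C(C)C)[C@@H]2C(=O)C1 | intermediate
18 | (3R,3aR,8aR)-3-hydroxy-6,8a-dimethyl-3-(propan-2-yl)-2,3,3a,5,8,8a-hexahydroazulen-4(1H)-one | CC1=CC[C@@]2(C)CC[C@@](O)(C(C)C)[C@@H]2C(=O)C1 | intermediate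
19 | (3R,3aS,4S,8aR)-6,8a-dimethyl-3-(propan-2-yl)-1,2,3,3a,4,5,8,8a-octahydroazulene-3,4-diol (jaeschkeanadiol) | CC1=CC[C@@]2(C)CC[C@@](O)(C(C)C)[C@@H]2[C@@H](O)C1 | intermediate
20 | p-coumaric acid, (E)-3-(4-hydroxyphenyl)prop-2-enoic acid | OC(=O)/C=C/c1ccc(O)cc1 | starting material
21 | tert-butyldimethylsilyl (E)-3-[4-(tert-butyldimethylsilyloxy)phenyl]prop-2-enoate | CC(C)(C)[Si](C)(C)OC(=O)/C=C/c1ccc(O[Si](C)(C)C(C)(C)C)cc1 | intermediate
22 | (E)-3-[4-(tert-butyldimethylsilyloxy)phenyl]prop-2-enoic acid | OC(=O)/C=C/c1ccc(O[Si](C)(C)C(C)(C)C)cc1 | intermediate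
23 | (3R,3aS,4S,8aR)-3-hydroxy-6,8a-dimethyl-3-(propan-2-yl)-1,2,3,3a,4,5,8,8a-octahydroazulen-4-yl (E)-3-[4-(tert-butyldimethylsilyloxy)phenyl]prop-2-enoate | CC1=CC[C@@]2(C)CC[C@@](O)(C(C)C)[C@@H]2[C@@H](OC(=O)/C=C/c2ccc(O[Si](C)(C)C(C)(C)C)cc2)C1 | intermediate
24 | (3R,3aS,4S,8aR)-3-hydroxy-6,8a-dimethyl-3-(propan-2-yl)-1,2,3,3a,4,5,8,8a-octahydroazulen-4-yl (E)-3-(4-hydroxyphenyl)prop-2-enoate | CC1=CC[C@@]2(C)CC[C@@](O)(C(C)C)[C@@H]2[C@@H](OC(=O)/C=C/c2ccc(O)cc2)C1 | target

**Step count and risk**

Total step count: 17. Longest linear sequence: 13 steps (steps 1–6, 10–14, 16, 17).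

Steps most likely to fail:

1. Step 10. The enol ether may attack the vinylogous carbon of the carbenoid instead of the carbenoid carbon. The catalyst may fail to override the facial bias of the chiral diene, which would give the C1 epimer. The donor–acceptor cyclopropane may open reversibly during heating, so that its configuration leaks before the Cope step. The fallback sets out from 4 and comes back at 17. Addition of 2-methylallylmagnesium chloride to 4 would give 3-methyl-1-[(5R)-2-methyl-5-(propan-2-yl)-5-(triethylsilyloxy)cyclopent-1-en-1-yl]but-3-en-1-ol F1. Dess–Martin oxidation would give the dienone F2. Hosomi–Sakurai conjugate allylation (allyltrimethylsilane, TiCl4, CH2Cl2, −78 °C) would install the C1 quaternary center and, after protonation at C5, give the allylated ketone F3; its C1 and C5 configurations would rest on substrate control and epimers would be separated. Ring-closing metathesis with the second-generation Grubbs catalyst RuCl2(=CHPh)(H2IMes)(PCy3) would then close ring B at C8=C9 to give 17, which rejoins the route in the second stage of step 13.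

2. Step 13. Facial selectivity in the protonation at C5 may be poor, which would give the cis-fused ketone, or the C8=C9 alkene may migrate into conjugation with the C6 ketone during desilylation. The fallback sets out from 16 and comes back at 17. Brief treatment with buffered HF·pyridine at 0 °C would stop at 17 as a mixture of C5 epimers. DBU in toluene would then equilibrate C5 toward the trans fusion (the cis fusion places C6 cis to the isopropyl group on ring A) and move the alkene into conjugation, to give (3R,3aR,8aS)-6,8a-dimethyl-3-(propan-2-yl)-3-(triethylsilyloxy)-2,3,3a,7,8,8a-hexahydroazulen-4(1H)-one F4. Formation of the extended dienolate with KOt-Bu (t-BuOH/THF) and a kinetic quench with AcOH at −78 °C would protonate at C7 and return the β,γ-unsaturated ketone 17 with the trans fusion, which goes on to 18 with HF·pyridine.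

3. Step 14. Ligand exchange at the hindered tertiary hydroxyl may be too slow for intramolecular hydride delivery, and forcing may bring in undirected reduction from the opposite face. The fallback sets out from 18 and comes back at 19. Silylation of 18 with Me2SiHCl and Et3N would give the dimethylsilyl ether (3R,3aR,8aR)-3-(dimethylsilyloxy)-6,8a-dimethyl-3-(propan-2-yl)-2,3,3a,5,8,8a-hexahydroazulen-4(1H)-one F5. SnCl4-catalysed intramolecular hydrosilylation (CH2Cl2, −78 °C) would deliver hydride to C6 from the side of the C4 oxygen and give the cyclic silylene acetal of the anti diol F6. HF·pyridine would then release 19.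

**Further compounds**

F1 | step 10 | 3-methyl-1-[(5R)-2-methyl-5-(propan-2-yl)-5-(triethylsilyloxy)cyclopent-1-en-1-yl]but-3-en-1-ol | CC(=C)CC(O)C1=C(C)CC[C@@]1(O[Si](CC)(CC)CC)C(C)C
F2 | step 10 | 3-methyl-1-[(5R)-2-methyl-5-(propan-2-yl)-5-(triethylsilyloxy)cyclopent-1-en-1-yl]but-3-en-1-one | CC(=C)CC(=O)C1=C(C)CC[C@@]1(O[Si](CC)(CC)CC)C(C)C
F3 | step 10 | 3-methyl-1-[(1R,2R,5R)-2-methyl-5-(propan-2-yl)-2-(prop-2-en-1-yl)-5-(triethylsilyloxy)cyclopentyl]but-3-en-1-one | C=CC[C@@]1(C)CC[C@@](O[Si](CC)(CC)CC)(C(C)C)[C@@H]1C(=O)CC(C)=C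
F4 | step 13 | (3R,3aR,8aS)-6,8a-dimethyl-3-(propan-2-yl)-3-(triethylsilyloxy)-2,3,3a,7,8,8a-hexahydroazulen-4(1H)-one | CC=1CC[C@@]2(C)CC[C@@](O[Si](CC)(CC)CC)(C(C)C)[C@@H]2C(=O)C=1
F5 | step 14 | (3R,3aR,8aR)-3-(dimethylsilyloxy)-6,8a-dimethyl-3-(propan-2-yl)-2,3,3a,5,8,8a-hexahydroazulen-4(1H)-one | CC1=CC[C@@]2(C)CC[C@@](O[SiH](C)C)(C(C)C)[C@@H]2C(=O)C1
F6 | step 14 | cyclic dimethylsilylene acetal of diol 19 (O–Si–O bridge between the C4 and C6 oxygens) | CC1=CC[C@@]2(C)CC[C@@]3(C(C)C)[C@@H]2[C@H](C1)O[Si](C)(C)O3
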